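**Retrosynthetic overview**

1. Ring B (chromene carbons C4a, C5, C6, C7, C8, C8a) carries five contiguous substituents — pyran C4 on C4a, prenyl on C5, the propyl chain on C6, OH on C8, O1 on C8a — and its only hydrogen on C7. It is built from open-chain precursors instead of being substituted.
2. Ring B is cut at C5–C6 and C4a–C8a. 5-Methylhex-4-enal supplies C4a, C5 and the C5 prenyl group. Ynone 13 supplies C6, C7, C8 and C8a, with ring A already on the C6 propyl chain and the future pyran oxygen as a tertiary propargylic ether on C8a.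
3. Ynone 13 comes from a ring A pentyne (from 7-hydroxydihydrocoumarin, which differentiates the two ring A oxygens) and an α-alkoxy Weinreb amide.
4. One thermal operation then closes the pyran ring (C4–C4a bond from the C8a propargyl ether) and turns the ring A O-prenyl ether into the C-(1,1-dimethylallyl) group; MOM cleavage ends the route.
5. Order of ring formation: ring A (purchased), ring B (step 9), pyran ring (step 10).

Key step: step 9

Remark: kazinol K has no stereocentre; for the non-isolated intermediates 18 and 19 the alkene geometry given is that of the reactive isomer.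

**Step 1**
Reactants: 1 7-hydroxy-3,4-dihydro-2H-chromen-2-one; 2 1-bromo-3-methylbut-2-ene
Product: 3 7-[(3-methylbut-2-en-1-yl)oxy]-3,4-dihydro-2H-chromen-2-one
Conditions: K2CO3, acetone, 56 °C
Reagents that add atoms: none
Why: Williamson etherification; the C7 phenol is the only acidic site and its phenoxide should be O-alkylated by the allylic bromide (SN2) without opening the lactone.

**Step 2**
Reactants: 3 7-[(3-methylbut-2-en-1-yl)oxy]-3,4-dihydro-2H-chromen-2-one
Product: 4 2-(3-hydroxypropyl)-5-[(3-methylbut-2-en-1-yl)oxy]phenol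
Conditions: LiAlH4, THF, 0 °C; aqueous work-up
Reagents that add atoms: none
Why: Hydride reduction of the aryl ester (lactone) should give the primary alcohol and free the ortho phenol, which keeps the two ring A oxygens differentiated; the aryl prenyl ether is inert to hydride.

**Step 3**
Reactants: 4 2-(3-hydroxypropyl)-5-[(3-methylbut-2-en-1-yl)oxy]phenol
Product: 5 3-{2-(methoxymethoxy)-4-[(3-methylbut-2-en-1-yl)oxy]phenyl}propan-1-ol
Conditions: MOMCl, K2CO3, acetone, 25 °C
Reagents that add atoms: chloromethyl methyl ether (MOMCl), COCCl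
Why: Chemoselective Williamson O-alkylation; K2CO3 deprotonates the phenol but not the primary alcohol, so only the aryl MOM ether should form.

**Step 4**
Reactants: 5 3-{2-(methoxymethoxy)-4-[(3-methylbut-2-en-1-yl)oxy]phenyl}propan-1-ol
Product: 6 1-(3-iodopropyl)-2-(methoxymethoxy)-4-[(3-methylbut-2-en-1-yl)oxy]benzene
Conditions: I2, PPh3, imidazole, CH2Cl2, 0 to 25 °C
Reagents that add atoms: iodine, II
Why: Appel-type iodination of the primary alcohol (SN2 on the alkoxyphosphonium ion) under imidazole-buffered conditions that should spare the acetal and the trisubstituted alkene.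

**Step 5**
Reactants: 6 1-(3-iodopropyl)-2-(methoxymethoxy)-4-[(3-methylbut-2-en-1-yl)oxy]benzene
Product: 7 2-(methoxymethoxy)-4-[(3-methylbut-2-en-1-yl)oxy]-1-(pent-4-yn-1-yl)benzene
Conditions: LiC≡CH·H2NCH2CH2NH2, DMSO, 10 to 25 °C
Reagents that add atoms: lithium acetylide ethylenediamine complex, [Li]C#C.NCCN
Why: SN2 alkylation of lithium acetylide by an unhindered primary iodide in DMSO, for which elimination should be minor.

**Step 6**
Reactants: 8 2-methyl-4-(trimethylsilyl)but-3-yn-2-ol; 9 2-chloro-N-methoxy-N-methylacetamide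
Product: 11 N-methoxy-N-methyl-2-{[2-methyl-4-(trimethylsilyl)but-3-yn-2-yl]oxy}acetamide, via sodium alkoxide 10 (not isolated)
Conditions: NaH, THF, 0 °C; then 9, n-Bu4NI (cat.), 0 to 25 °C
Reagents that add atoms: none
Why: Williamson etherification of the tertiary propargylic alkoxide with an α-chloro amide, an SN2-reactive electrophile that cannot eliminate; the C-silyl group masks the acidic alkyne C–H for step 7.

**Step 7**
Reactants: 7 2-(methoxymethoxy)-4-[(3-methylbut-2-en-1-yl)oxy]-1-(pent-4-yn-1-yl)benzene; 11 N-methoxy-N-methyl-2-{[2-methyl-4-(trimethylsilyl)but-3-yn-2-yl]oxy}acetamide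
Product: 13 7-{2-(methoxymethoxy)-4-[(3-methylbut-2-en-1-yl)oxy]phenyl}-1-{[2-methyl-4-(trimethylsilyl)but-3-yn-2-yl]oxy}hept-3-yn-2-one, via lithium acetylide 12 (not isolated)
Conditions: n-BuLi, THF, −78 °C; then 11, −78 to −20 °C; AcOH quench at −78 °C
Reagents that add atoms: none
Why: Weinreb ketone synthesis; the acetylide should add once to the N-methoxy-N-methylamide through a chelated tetrahedral intermediate, and the cold acidic quench releases the ynone while protonating the liberated amine.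

**Step 8**
Reactants: 14 2-methylbut-3-en-2-ol; 15 ethyl vinyl ether
Product: 17 5-methylhex-4-enal, via allyl vinyl ether 16 (not isolated)
Conditions: Hg(OAc)2 (cat.), ethyl vinyl ether (excess), 35 °C; then sealed tube, 130 °C
Reagents that add atoms: none
Why: Transvinylation followed by aliphatic Claisen rearrangement ([3,3]-sigmatropic) of the tertiary allyl vinyl ether should give the γ,δ-unsaturated aldehyde whose α-carbon already bears the prenyl group.

**Step 9**
Reactants: 13 7-{2-(methoxymethoxy)-4-[(3-methylbut-2-en-1-yl)oxy]phenyl}-1-{[2-methyl-4-(trimethylsilyl)but-3-yn-2-yl]oxy}hept-3-yn-2-one; 17 5-methylhex-4-enal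
Product: 21 2-[(2-methylbut-3-yn-2-yl)oxy]-4-(3-methylbut-2-en-1-yl)-5-(3-{2-(methoxymethoxy)-4-[(3-methylbut-2-en-1-yl)oxy]phenyl}propyl)phenol, via enamine 18 (not isolated), via aminodienone 19 (not isolated), via silylated phenol 20 (not isolated)
Conditions: 17, pyrrolidine, 4 Å MS, Et2O, 0 °C; 13, EtOH, 0 to 25 °C; AcOH (5 equiv), 50 °C; evaporate; K2CO3 (cat.), MeOH, 25 °C
Reagents that add atoms: none
Why: Proposed new method: the preformed pyrrolidine enamine 18, which has a single nucleophilic carbon (the future C5), should add to the β-carbon of ynone 13 (the future C6) in a Stork enamine Michael addition, run in ethanol so that the zwitterion is protonated instead of closing to a cyclobutene, to give the push-pull aminodienone 19. Acetic acid then protonates C5, and the enol of the α'-alkoxy ketone (C8=C8a) attacks the iminium carbon C4a in a 6-(enolendo)-exo-trig Mannich closure; loss of pyrrolidine and tautomerisation should deliver the phenol, with the ynone carbonyl as the C8 hydroxyl and the tertiary propargylic ether on C8a. The closest known reaction types are the Bohlmann–Rahtz heteroannulation (enamine plus ynone, aminodienone, acid-promoted cyclodehydration) and amine-mediated Michael/aldol benzannulations; here the enamine is tertiary, so nitrogen cannot close and the carbon nucleophile does. No stereocentre is formed. The step needs the Michael mode, E/Z equilibration of 19 and ring closure at C8a: the protic solvent favours the first, reversible C-protonation of the dienamine allows the second, and the third is the only six-membered closure open to the iminium (C7 is vinylic, the propyl carbon would give a four-membered ring), so the pattern C5 prenyl, C6 chain, C7 H is fixed by the two fragments. The C-silyl group, the MOM acetal and the aryl prenyl ether should be inert to amine and acetic acid, and K2CO3 in methanol then removes the silyl group.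

**Step 10**
Reactants: 21 2-[(2-methylbut-3-yn-2-yl)oxy]-4-(3-methylbut-2-en-1-yl)-5-(3-{2-(methoxymethoxy)-4-[(3-methylbut-2-en-1-yl)oxy]phenyl}propyl)phenol
Product: 23 6-(3-{4-hydroxy-2-(methoxymethoxy)-5-(2-methylbut-3-en-2-yl)phenyl}propyl)-2,2-dimethyl-5-(3-methylbut-2-en-1-yl)-2H-chromen-8-ol, via chromene prenyl ether 22 (not isolated)
Conditions: PhNEt2, Ar, 140 °C then 195 °C
Reagents that add atoms: none
Why: Two sigmatropic cascades in one pot: aryl propargyl ether Claisen rearrangement, [1,5]-H shift and oxa-6π electrocyclisation should close the pyran ring at C4a (the only free ortho position), and at the higher temperature the ring A aryl prenyl ether should undergo aromatic Claisen rearrangement to the less hindered ortho carbon (the other lies between two oxygen substituents).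

**Step 11**
Reactants: 23 6-(3-{4-hydroxy-2-(methoxymethoxy)-5-(2-methylbut-3-en-2-yl)phenyl}propyl)-2,2-dimethyl-5-(3-methylbut-2-en-1-yl)-2H-chromen-8-ol
Product: 24 kazinol K, 4-{3-[8-hydroxy-2,2-dimethyl-5-(3-methylbut-2-en-1-yl)-2H-chromen-6-yl]propyl}-6-(2-methylbut-3-en-2-yl)benzene-1,3-diol
Conditions: HCl (0.1 M) in MeOH, 40 °C
Reagents that add atoms: none
Why: Acid-catalysed acetal methanolysis of the single aryl MOM ether under mild conditions that prenylated chromenes and o-(1,1-dimethylallyl)phenols are expected to tolerate.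

**Compound list**

1 | 7-hydroxy-3,4-dihydro-2H-chromen-2-one | O=C1CCc2ccc(O)cc2O1 | starting material
2 | 1-bromo-3-methylbut-2-ene | CC(C)=CCBr | starting material
3 | 7-[(3-methylbut-2-en-1-yl)oxy]-3,4-dihydro-2H-chromen-2-one | O=C1CCc2ccc(OCC=C(C)C)cc2O1 | intermediate
4 | 2-(3-hydroxypropyl)-5-[(3-methylbut-2-en-1-yl)oxy]phenol | OCCCc1ccc(OCC=C(C)C)cc1O | intermediate
5 | 3-{2-(methoxymethoxy)-4-[(3-methylbut-2-en-1-yl)oxy]phenyl}propan-1-ol | OCCCc1ccc(OCC=C(C)C)cc1OCOC | intermediate
6 | 1-(3-iodopropyl)-2-(methoxymethoxy)-4-[(3-methylbut-2-en-1-yl)oxy]benzene | ICCCc1ccc(OCC=C(C)C)cc1OCOC | intermediate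
7 | 2-(methoxymethoxy)-4-[(3-methylbut-2-en-1-yl)oxy]-1-(pent-4-yn-1-yl)benzene | C#CCCCc1ccc(OCC=C(C)C)cc1OCOC | intermediate
8 | 2-methyl-4-(trimethylsilyl)but-3-yn-2-ol | CC(C)(O)C#C[Si](C)(C)C | starting material
9 | 2-chloro-N-methoxy-N-methylacetamide | CON(C)C(=O)CCl | starting material
10 | sodium 2-methyl-4-(trimethylsilyl)but-3-yn-2-olate | CC(C)([O-])C#C[Si](C)(C)C.[Na+] | intermediate
11 | N-methoxy-N-methyl-2-{[2-methyl-4-(trimethylsilyl)but-3-yn-2-yl]oxy}acetamide | CON(C)C(=O)COC(C)(C)C#C[Si](C)(C)C | intermediate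
12 | lithium acetylide of 7 | [Li]C#CCCCc1ccc(OCC=C(C)C)cc1OCOC | intermediate
13 | 7-{2-(methoxymethoxy)-4-[(3-methylbut-2-en-1-yl)oxy]phenyl}-1-{[2-methyl-4-(trimethylsilyl)but-3-yn-2-yl]oxy}hept-3-yn-2-one | C[Si](C)(C)C#CC(C)(C)OCC(=O)C#CCCCc1ccc(OCC=C(C)C)cc1OCOC | intermediate
14 | 2-methylbut-3-en-2-ol | CC(C)(O)C=C | starting material
15 | ethyl vinyl ether | CCOC=C | starting material
16 | 3-(ethenyloxy)-3-methylbut-1-ene | C=COC(C)(C)C=C | intermediate
17 | 5-methylhex-4-enal | CC(C)=CCCC=O | intermediate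
18 | 1-[(1E)-5-methylhexa-1,4-dien-1-yl]pyrrolidine | CC(C)=CC/C=C/N1CCCC1 | intermediate
19 | (3Z,5E)-4-(3-{2-(methoxymethoxy)-4-[(3-methylbut-2-en-1-yl)oxy]phenyl}propyl)-5-(3-methylbut-2-en-1-yl)-1-{[2-methyl-4-(trimethylsilyl)but-3-yn-2-yl]oxy}-6-(pyrrolidin-1-yl)hexa-3,5-dien-2-one | N1(CCCC1)/C=C(CC=C(C)C)/C(CCCc2ccc(OCC=C(C)C)cc2OCOC)=C\C(=O)COC(C)(C)C#C[Si](C)(C)C | intermediate
20 | 5-(3-{2-(methoxymethoxy)-4-[(3-methylbut-2-en-1-yl)oxy]phenyl}propyl)-4-(3-methylbut-2-en-1-yl)-2-{[2-methyl-4-(trimethylsilyl)but-3-yn-2-yl]oxy}phenol | C[Si](C)(C)C#CC(C)(C)Oc1cc(CC=C(C)C)c(CCCc2ccc(OCC=C(C)C)cc2OCOC)cc1O | intermediate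
21 | 2-[(2-methylbut-3-yn-2-yl)oxy]-4-(3-methylbut-2-en-1-yl)-5-(3-{2-(methoxymethoxy)-4-[(3-methylbut-2-en-1-yl)oxy]phenyl}propyl)phenol | C#CC(C)(C)Oc1cc(CC=C(C)C)c(CCCc2ccc(OCC=C(C)C)cc2OCOC)cc1O | intermediate
22 | 2,2-dimethyl-5-(3-methylbut-2-en-1-yl)-6-(3-{2-(methoxymethoxy)-4-[(3-methylbut-2-en-1-yl)oxy]phenyl}propyl)-2H-chromen-8-ol | CC(C)=CCOc1ccc(CCCc2cc(O)c3OC(C)(C)C=Cc3c2CC=C(C)C)c(OCOC)c1 | intermediate
23 | 6-(3-{4-hydroxy-2-(methoxymethoxy)-5-(2-methylbut-3-en-2-yl)phenyl}propyl)-2,2-dimethyl-5-(3-methylbut-2-en-1-yl)-2H-chromen-8-ol | C=CC(C)(C)c1cc(CCCc2cc(O)c3OC(C)(C)C=Cc3c2CC=C(C)C)c(OCOC)cc1O | intermediate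
24 | kazinol K | C=CC(C)(C)c1cc(CCCc2cc(O)c3c(c2CC=C(C)C)C=CC(C)(C)O3)c(O)cc1O | target

**Step count**

Total step count: 11. Longest linear sequence: 9 steps (1, 2, 3, 4, 5, 7, 9, 10, 11) from compound 1.

**Steps most likely to fail**

1. Step 9 (Proposed new method). The enamine may react with the ynone by [2+2] cycloaddition and ring opening (two-carbon insertion) instead of Michael addition. The aminodienone may also stall because it fails to isomerise or to close, or the ynone may be lost by isomerisation to the allenone and oligomerisation. The fallback builds ring B on a carbocyclic template by known reactions; it sets out from iodide 6 and comes back at 24.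
 - Alkylation of the kinetic lithium enolate of commercial 3-ethoxycyclohex-2-en-1-one (LiN(i-Pr)2, THF, DMPU, −78 to 25 °C) with 6 gives racemic 3-ethoxy-6-(3-{2-(methoxymethoxy)-4-[(3-methylbut-2-en-1-yl)oxy]phenyl}propyl)cyclohex-2-en-1-one F1.
 - Addition of CH2=CHCH2MgBr and dilute HCl work-up (Stork–Danheiser transposition) gives racemic 3-(prop-2-en-1-yl)-4-(3-arylpropyl)cyclohex-2-en-1-one F2.
 - α'-Hydroxylation of its kinetic enolate with 2-(phenylsulfonyl)-3-phenyloxaziridine gives the 6-hydroxy enone F3, and MOMCl/i-Pr2NEt gives the 6-(methoxymethoxy) enone F4.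
 - α'-Selenenylation (LiN(i-Pr)2, PhSeBr) and selenoxide elimination (H2O2, pyridine) aromatise the ring to 2-(methoxymethoxy)-5-(prop-2-en-1-yl)-4-(3-arylpropyl)phenol F5.
 - Cross-metathesis with 2-methylbut-2-ene (second-generation Grubbs catalyst, RuCl2(=CHPh)(PCy3)(H2IMes)) gives the 5-(3-methylbut-2-en-1-yl)phenol F6.
 - O-Alkylation with 3-chloro-3-methylbut-1-yne (CuCl2 cat., DBU, MeCN, 0 °C) gives the aryl 2-methylbut-3-yn-2-yl ether F7.
 - The thermal conditions of step 10 give 8-O,2'-O-bis(methoxymethyl) kazinol K F8, and HCl in MeOH as in step 11 gives 24.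

2. Step 10. Migration of the ring A prenyl group to the carbon between the two oxygens, abnormal Claisen rearrangement or cyclisation of the freed o-(1,1-dimethylallyl)phenol at 195 °C, and thermal degradation of the chromene may erode the material. The fallback separates the two events and traps the rearranged phenol; it sets out from 21 and comes back at 23.
 - Heating 21 at 140 °C only gives chromene 22, which is isolated.
 - Heating 22 in Ac2O/NaOAc/PhNEt2 at 190 °C carries out the aromatic Claisen rearrangement with in situ acetylation and gives 8-O,4'-O-diacetyl-2'-O-(methoxymethyl) kazinol K F9.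
 - K2CO3 in MeOH removes both acetates and gives 23.

3. Step 7. The acetylide may deprotonate the α-alkoxy amide instead of adding, and the liberated N,O-dimethylhydroxylamine may add to the ynone in conjugate fashion during warming or quench. The fallback reaches the ynone at the alcohol oxidation level; it sets out from 11 and 7 and comes back at 13.
 - Reduction of 11 with i-Bu2AlH (THF, −78 °C) gives 2-{[2-methyl-4-(trimethylsilyl)but-3-yn-2-yl]oxy}acetaldehyde F10.
 - Addition of lithium acetylide 12 (from 7 and n-BuLi) gives the racemic propargylic alcohol 7-{2-(methoxymethoxy)-4-[(3-methylbut-2-en-1-yl)oxy]phenyl}-1-{[2-methyl-4-(trimethylsilyl)but-3-yn-2-yl]oxy}hept-3-yn-2-ol F11.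
 - Oxidation with MnO2 (CH2Cl2, 25 °C) gives 13.

**Further compounds**

F1 | step 9 | 3-ethoxy-6-(3-{2-(methoxymethoxy)-4-[(3-methylbut-2-en-1-yl)oxy]phenyl}propyl)cyclohex-2-en-1-one (racemic) | CCOC1=CC(=O)C(CCCc2ccc(OCC=C(C)C)cc2OCOC)CC1
F2 | step 9 | 4-(3-{2-(methoxymethoxy)-4-[(3-methylbut-2-en-1-yl)oxy]phenyl}propyl)-3-(prop-2-en-1-yl)cyclohex-2-en-1-one (racemic) | C=CCC1=CC(=O)CCC1CCCc2ccc(OCC=C(C)C)cc2OCOC
F3 | step 9 | 6-hydroxy-4-(3-{2-(methoxymethoxy)-4-[(3-methylbut-2-en-1-yl)oxy]phenyl}propyl)-3-(prop-2-en-1-yl)cyclohex-2-en-1-one (racemic, mixture of diastereomers) | C=CCC1=CC(=O)C(O)CC1CCCc2ccc(OCC=C(C)C)cc2OCOC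
F4 | step 9 | 6-(methoxymethoxy)-4-(3-{2-(methoxymethoxy)-4-[(3-methylbut-2-en-1-yl)oxy]phenyl}propyl)-3-(prop-2-en-1-yl)cyclohex-2-en-1-one (racemic, mixture of diastereomers) | C=CCC1=CC(=O)C(OCOC)CC1CCCc2ccc(OCC=C(C)C)cc2OCOC
F5 | step 9 | 2-(methoxymethoxy)-4-(3-{2-(methoxymethoxy)-4-[(3-methylbut-2-en-1-yl)oxy]phenyl}propyl)-5-(prop-2-en-1-yl)phenol | C=CCc1cc(O)c(OCOC)cc1CCCc2ccc(OCC=C(C)C)cc2OCOC
F6 | step 9 | 2-(methoxymethoxy)-4-(3-{2-(methoxymethoxy)-4-[(3-methylbut-2-en-1-yl)oxy]phenyl}propyl)-5-(3-methylbut-2-en-1-yl)phenol | CC(C)=CCc1cc(O)c(OCOC)cc1CCCc2ccc(OCC=C(C)C)cc2OCOC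
F7 | step 9 | 1-(methoxymethoxy)-2-[(2-methylbut-3-yn-2-yl)oxy]-4-(3-methylbut-2-en-1-yl)-5-(3-{2-(methoxymethoxy)-4-[(3-methylbut-2-en-1-yl)oxy]phenyl}propyl)benzene | CC(C)=CCc1cc(OC(C)(C)C#C)c(OCOC)cc1CCCc2ccc(OCC=C(C)C)cc2OCOC
F8 | step 9 | 8-O,2'-O-bis(methoxymethyl) kazinol K | C=CC(C)(C)c1cc(CCCc2cc(OCOC)c3OC(C)(C)C=Cc3c2CC=C(C)C)c(OCOC)cc1O
F9 | step 10 | 8-O,4'-O-diacetyl-2'-O-(methoxymethyl) kazinol K | C=CC(C)(C)c1cc(CCCc2cc(OC(C)=O)c3OC(C)(C)C=Cc3c2CC=C(C)C)c(OCOC)cc1OC(C)=O
F10 | step 7 | 2-{[2-methyl-4-(trimethylsilyl)but-3-yn-2-yl]oxy}acetaldehyde | O=CCOC(C)(C)C#C[Si](C)(C)C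
F11 | step 7 | 7-{2-(methoxymethoxy)-4-[(3-methylbut-2-en-1-yl)oxy]phenyl}-1-{[2-methyl-4-(trimethylsilyl)but-3-yn-2-yl]oxy}hept-3-yn-2-ol (racemic) | C[Si](C)(C)C#CC(C)(C)OCC(O)C#CCCCc1ccc(OCC=C(C)C)cc1OCOC
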